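**Assumptions:** The target is read as the trans (1S,2R) isomer. The two O‑TBS guaiacyl building blocks 7 and 9 are taken as purchasable catalogue items; if not, each is one TBSCl/imidazole step from 4‑bromoguaiacol or vanillin.

## Retrosynthetic overview

1. Target 13 ⇐ desilylation and DIBAL reduction of the fused α‑alkylidene lactone 11.
2. 11 ⇐ intramolecular Friedel–Crafts closure (C1–C8a) of the benzylic cation from (E)‑α‑arylidene‑γ‑aryl lactone 10; C1 is set trans to C2.
3. 10 ⇐ aldol condensation of lactone 8 with aldehyde 9; 8 ⇐ aryl Grignard from 7 plus aldehyde 6; 6 ⇐ ozonolysis of ester 5.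
4. Key step: 5 ⇐ Johnson–Claisen [3,3] rearrangement of (S,E)‑allylic alcohol 3. It forms the C2–C3 (lignan 8–8′) bond and transfers the purchased carbinol chirality to C2. 3 ⇐ cross‑metathesis of (S)‑but‑3‑en‑2‑ol 1.
5. Ring order: temporary γ‑lactone (step 4) → carbocyclic ring of the dihydronaphthalene, with re‑lactonisation to the fused lactone (step 6) → lactone opened by reduction (step 7).

## Route

**Step 1**
Reactants: 1, (S)‑but‑3‑en‑2‑ol; 2, allyloxy(tert‑butyl)dimethylsilane (3 equiv)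
Product: 3, (2S,3E)‑5‑[(tert‑butyldimethylsilyl)oxy]pent‑3‑en‑2‑ol
Conditions: Hoveyda–Grubbs II (3 mol %), CH2Cl2, 40 °C; E isomer isolated (AgNO3–SiO2 if needed)
Reagents that add atoms: none beyond reactant 2 (C=CCO[Si](C)(C)C(C)(C)C)
Why: Olefin cross‑metathesis of a secondary allylic alcohol with an allyl ether is E‑selective and leaves the purchased carbinol stereocentre untouched.

**Step 2**
Reactants: 3; 4, triethyl orthoacetate
Product: 5, ethyl (3S,4E)‑3‑{[(tert‑butyldimethylsilyl)oxy]methyl}hex‑4‑enoate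
Conditions: MeC(OEt)3 (6 equiv), EtCO2H (5 mol %), 140 °C, EtOH distilled off
Reagents that add atoms: triethyl orthoacetate (4), CCOC(C)(OCC)OCC
Why: Johnson–Claisen [3,3]‑sigmatropic rearrangement through a chair transition state with the methyl group equatorial forms the C2–C3 bond suprafacially, so the (S)‑carbinol is converted with 1,3‑chirality transfer into the new (S) carbon stereocentre (target C2) and an E‑propenyl group.

**Step 3**
Reactants: 5
Product: 6, ethyl (3R)‑4‑[(tert‑butyldimethylsilyl)oxy]‑3‑formylbutanoate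
Conditions: O3, CH2Cl2, −78 °C; PPh3, −78 °C → rt; used crude
Reagents that add atoms: ozone, [O-][O+]=O
Why: Ozonolysis cleaves the only alkene (no arenes are present yet) to the C1 aldehyde without touching the stereocentre; the descriptor changes only through CIP priorities.

**Step 4**
Reactants: 6; 7, (4‑bromo‑2‑methoxyphenoxy)(tert‑butyl)dimethylsilane
Product: 8, (4R,5RS)‑4‑{[(tert‑butyldimethylsilyl)oxy]methyl}‑5‑{4‑[(tert‑butyldimethylsilyl)oxy]‑3‑methoxyphenyl}oxolan‑2‑one (C5 epimers)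
Conditions: 7, Mg, THF (ArMgBr, 1.05 equiv); add to 6, THF, −78 → 0 °C; aq. NH4Cl; PPTS (cat.), CH2Cl2, rt
Reagents that add atoms: aryl bromide 7 (as its Grignard), COc1cc(Br)ccc1O[Si](C)(C)C(C)(C)C
Why: Chemoselective Grignard addition to the aldehyde followed by γ‑lactonisation; the new C5 (target C1) centre forms as a mixture, which does not matter because it is ionised in step 6.

**Step 5**
Reactants: 8; 9, 4‑[(tert‑butyldimethylsilyl)oxy]‑3‑methoxybenzaldehyde
Product: 10, (3E,4R,5RS)‑3‑{4‑[(tert‑butyldimethylsilyl)oxy]‑3‑methoxybenzylidene}‑4‑{[(tert‑butyldimethylsilyl)oxy]methyl}‑5‑{4‑[(tert‑butyldimethylsilyl)oxy]‑3‑methoxyphenyl}oxolan‑2‑one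
Conditions: LiHMDS, THF, −78 °C; 9; then MsCl, Et3N, 0 °C; DBU, 0 °C → rt (one pot)
Reagents that add atoms: aldehyde 9, COc1cc(C=O)ccc1O[Si](C)(C)C(C)(C)C
Why: Aldol condensation (aldol addition, then E1cB elimination of the mesylate) gives the thermodynamic E‑arylidene lactone, with the aryl group syn to C4 as needed for ring closure; C4 is β to the enolate and is not epimerised.

**Step 6**
Reactants: 10
Product: 11, (3aR,4S)‑6‑[(tert‑butyldimethylsilyl)oxy]‑4‑{4‑[(tert‑butyldimethylsilyl)oxy]‑3‑methoxyphenyl}‑7‑methoxy‑3a,4‑dihydronaphtho[2,3‑c]furan‑1(3H)‑one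
Conditions: TFA–CH2Cl2 (1:1), H2O (2 equiv), 0 °C → rt
Reagents that add atoms: none
Why: The p‑siloxybenzylic lactone C–O ionises in TFA like a PMB ester, and the cation undergoes intramolecular Friedel–Crafts alkylation para to OMe, anti to the C2 substituent, which sets C1 (S) trans to C2; both C5 epimers converge, the primary TBS is cleaved, and the hydroxy acid lactonises.

**Step 7**
Reactants: 11
Product: 12, [(1S,2R)‑7‑[(tert‑butyldimethylsilyl)oxy]‑1‑{4‑[(tert‑butyldimethylsilyl)oxy]‑3‑methoxyphenyl}‑6‑methoxy‑1,2‑dihydronaphthalene‑2,3‑diyl]dimethanol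
Conditions: DIBAL‑H (4 equiv), CH2Cl2, −78 → 0 °C; Rochelle salt work‑up
Reagents that add atoms: none
Why: DIBAL 1,2‑reduction of the conjugated lactone gives the allylic/primary diol without reducing the styrenic C3=C4 bond or touching either stereocentre.

**Step 8**
Reactants: 12
Product: 13, [(1S,2R)‑7‑hydroxy‑1‑(4‑hydroxy‑3‑methoxyphenyl)‑6‑methoxy‑1,2‑dihydronaphthalene‑2,3‑diyl]dimethanol (target, CID10473569)
Conditions: TBAF/AcOH (1:1, 2.5 equiv), THF, 0 °C
Reagents that add atoms: none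
Why: Buffered fluoride desilylation frees both phenols while avoiding phenoxide‑driven quinone‑methide chemistry of the p‑hydroxystyrene/allylic alcohol.

## Compound list

1 | (S)‑but‑3‑en‑2‑ol | C[C@H](O)C=C | starting material
2 | allyloxy(tert‑butyl)dimethylsilane | C=CCO[Si](C)(C)C(C)(C)C | starting material
3 | (2S,3E)‑5‑(TBSO)pent‑3‑en‑2‑ol | C[C@H](O)/C=C/CO[Si](C)(C)C(C)(C)C | intermediate
4 | triethyl orthoacetate | CCOC(C)(OCC)OCC | starting material
5 | ethyl (3S,4E)‑3‑(TBSO‑methyl)hex‑4‑enoate | CCOC(=O)C[C@H](CO[Si](C)(C)C(C)(C)C)/C=C/C | intermediate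
6 | ethyl (3R)‑4‑(TBSO)‑3‑formylbutanoate | CCOC(=O)C[C@H](CO[Si](C)(C)C(C)(C)C)C=O | intermediate
7 | (4‑bromo‑2‑methoxyphenoxy)(tert‑butyl)dimethylsilane | COc1cc(Br)ccc1O[Si](C)(C)C(C)(C)C | starting material
8 | (4R,5RS)‑4‑(TBSO‑methyl)‑5‑(4‑TBSO‑3‑methoxyphenyl)oxolan‑2‑one | O=C1C[C@H](CO[Si](C)(C)C(C)(C)C)C(c2ccc(O[Si](C)(C)C(C)(C)C)c(OC)c2)O1 | intermediate (C5 epimers)
9 | 4‑(TBSO)‑3‑methoxybenzaldehyde | COc1cc(C=O)ccc1O[Si](C)(C)C(C)(C)C | starting material
10 | (3E,4R,5RS)‑3‑(4‑TBSO‑3‑methoxybenzylidene)‑4‑(TBSO‑methyl)‑5‑(4‑TBSO‑3‑methoxyphenyl)oxolan‑2‑one | O=C1/C(=C/c2ccc(O[Si](C)(C)C(C)(C)C)c(OC)c2)[C@H](CO[Si](C)(C)C(C)(C)C)C(c2ccc(O[Si](C)(C)C(C)(C)C)c(OC)c2)O1 | intermediate (C5 epimers)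
11 | (3aR,4S)‑6‑(TBSO)‑4‑(4‑TBSO‑3‑methoxyphenyl)‑7‑methoxy‑3a,4‑dihydronaphtho[2,3‑c]furan‑1(3H)‑one | COc1cc([C@H]2c3cc(O[Si](C)(C)C(C)(C)C)c(OC)cc3C=C4C(=O)OC[C@H]24)ccc1O[Si](C)(C)C(C)(C)C | intermediate
12 | (1S,2R)‑bis‑TBS diol | COc1cc([C@H]2c3cc(O[Si](C)(C)C(C)(C)C)c(OC)cc3C=C(CO)[C@@H]2CO)ccc1O[Si](C)(C)C(C)(C)C | intermediate
13 | [(1S,2R)‑7‑hydroxy‑1‑(4‑hydroxy‑3‑methoxyphenyl)‑6‑methoxy‑1,2‑dihydronaphthalene‑2,3‑diyl]dimethanol | COc1cc([C@H]2c3cc(O)c(OC)cc3C=C(CO)[C@@H]2CO)ccc1O | target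

## Totals and risks

Total steps: 8. Longest linear sequence: 8 (1 → 13).

Steps most likely to fail:

1. **Step 6 (cationic ring closure).** The C1 cation could lose the C2–H to give an achiral bis‑arylidene diene, which would erode ee, or could alkylate sluggishly because the nucleophilic ring is conjugated to the carbonyl. Fallback: cyclise at the saturated stage instead. Conjugate‑reduce the arylidene of 10, run the conidendrin‑type Friedel–Crafts closure on the non‑conjugated benzyl arm, then reinstall C3=C4 by lactone α‑selenenylation and selenoxide elimination.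
2. **Step 1 (cross‑metathesis).** Any Z‑3 carried forward gives the enantiomeric series in the Claisen step. Fallback: build 3 from (S)‑but‑3‑yn‑2‑ol by C‑hydroxymethylation of the dianion with paraformaldehyde, selective primary silylation, and Red‑Al trans‑reduction, which gives only the E isomer.
3. **Step 4 (Grignard on aldehyde 6).** The α‑branched, β‑silyloxy aldehyde can epimerise or eliminate under basic conditions. Fallback: avoid the aldehyde electrophile. Pinnick‑oxidise 6 to the acid, make the aryl ketone by Pd‑catalysed acylation of the arylzinc with the acid chloride, then reduce with NaBH4 and lactonise to 8.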